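## Plan

1. Numbering (bisabolane): ring C1–C6 with methyl C15 on C3, ketone C4, ester on C5, side chain C7(=C14)–C8(OAc)–C9–C10=C11 on C6. Retrosynthetic cuts, in order: C4=O back to C4–OH, the epoxide oxygen, the angelate acyl–O bond, O–C5, the acetate O–C8 bond (cut with inversion), C7=C14, then C1–C2 and C5–C6 together, the two Si–O bonds of a tether, C7–vinyl and C9–C10.
2. Forward: an acyclic α′-hydroxy vinyl ketone (C1 and C6–C13) is tied through O8–Si–O4 to the dienol of 3-methylbut-3-en-2-one (C2–C5 and C15). One thermal [4+2] event closes the cyclohexene and, transiently, an eight-membered silaketal ring (bicyclo[5.3.1]). The tether is then spent as the regiodefined enol ether of a Saegusa–Ito oxidation, and the monocyclic enone is oxidised at C5, C2 and C3.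
3. Enabling feature: the oxygen on ring carbon C4 and the oxygen on side-chain carbon C8 are 1,5-related across the C5–C6 bond, so one silicon atom can bridge an enol ether at C4 and the C8 alkoxide. This makes the cycloaddition a type 2 intramolecular reaction whose short tether forces the 1,3-relation of C4–O and the C6 acyl group, which an untethered 2-siloxydiene would not give.
4. Stereochemistry: C8 comes from methyl (R)-glycidate, relays to C6 in the cycloaddition and is inverted to 8S when the acetate is installed. C5–O enters anti to the C6 side chain; the temporary C4–OH comes from axial hydride delivery and directs the epoxide to the face syn to the side chain; the Z-ester geometry comes from angelic acid.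

Key step: step 5

Remark: the sense of the C8-to-C6 relay in step 5 is taken from the tether-endo, s-cis-enone transition-state model, not from a measured case. That model calls for the 8R carbinol, which is why the acetate is introduced with inversion in step 8.

## Route

Step 1
Reactants: 1 methyl (2R)-oxirane-2-carboxylate; 2 (2-methylprop-1-en-1-yl)magnesium bromide
Product: 3 methyl (2R)-2-hydroxy-5-methylhex-4-enoate
Conditions: CuI (10 mol %), THF, −78 to −40 °C; aq. NH4Cl
Reagents that add atoms: (2-methylprop-1-en-1-yl)magnesium bromide, CC(C)=C[Mg]Br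
Why: Copper-catalysed Grignard opening of the epoxide at its unsubstituted carbon (SN2) should outrun ester addition at low temperature and leaves the existing stereocentre, the future C8, untouched.

Step 2
Reactants: 3 methyl (2R)-2-hydroxy-5-methylhex-4-enoate; 4 N,O-dimethylhydroxylamine hydrochloride
Product: 5 (2R)-2-hydroxy-N-methoxy-N,5-dimethylhex-4-enamide
Conditions: iPrMgCl (4.5 equiv), THF, −20 to 0 °C
Reagents that add atoms: N,O-dimethylhydroxylamine hydrochloride, CNOC.Cl
Why: Direct aminolysis of the ester by the magnesium amide of the hydroxylamine (Weinreb amide formation) runs through the magnesium alkoxide, which also shields the α-centre from enolisation.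

Step 3
Reactants: 5 (2R)-2-hydroxy-N-methoxy-N,5-dimethylhex-4-enamide; 6 vinylmagnesium bromide
Product: 7 (4R)-4-hydroxy-7-methylocta-1,6-dien-3-one
Conditions: CH2=CHMgBr (3 equiv), THF, −78 to 0 °C; poured into cold 1 M HCl; used at once
Reagents that add atoms: vinylmagnesium bromide, C=C[Mg]Br
Why: Grignard addition to the Weinreb amide stops at the chelated tetrahedral intermediate, and the inverse acidic quench keeps the released hydroxylamine protonated so that it cannot add to the new enone.

Step 4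
Reactants: 8 3-methylbut-3-en-2-one; 9 dichlorodi(propan-2-yl)silane; 7 (4R)-4-hydroxy-7-methylocta-1,6-dien-3-one
Product: 12 (4R)-7-methyl-4-({[(3-methylbuta-1,3-dien-2-yl)oxy]di(propan-2-yl)silyl}oxy)octa-1,6-dien-3-one, via lithium 3-methylbuta-1,3-dien-2-olate 10 (not isolated), via chloro(dienyloxy)di(propan-2-yl)silane 11 (not isolated)
Conditions: 8, LiN(iPr)2, THF, −78 °C; added to 9 (3 equiv), −78 °C to rt; volatiles removed in vacuo; then 7, Et3N, DMAP (cat.), CH2Cl2, 0 °C to rt
Reagents that add atoms: 3-methylbut-3-en-2-one, CC(=O)C(C)=C; dichlorodi(propan-2-yl)silane, CC(C)[Si](Cl)(Cl)C(C)C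
Why: Kinetic deprotonation of the only α-methyl group gives the cross-conjugated dienolate, whose O-silylation by excess dichlorosilane followed by amine-mediated silylation of the secondary alcohol is the usual stepwise assembly of an unsymmetrical silaketal (temporary silicon tether) and touches no stereocentre.

Step 5
Reactants: 12 (4R)-7-methyl-4-({[(3-methylbuta-1,3-dien-2-yl)oxy]di(propan-2-yl)silyl}oxy)octa-1,6-dien-3-one
Product: 13 (5R,7R)-10-methyl-5-(3-methylbut-2-en-1-yl)-3,3-di(propan-2-yl)-2,4-dioxa-3-silabicyclo[5.3.1]undec-1(10)-en-6-one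
Conditions: toluene (0.01 M), BHT (cat.), 110 °C, base-washed sealed vessel
Reagents that add atoms: none
Why: A thermal, concerted [4π+2π] cycloaddition of the 2-siloxydiene onto the vinyl ketone is expected, i.e. a type 2 intramolecular Diels–Alder reaction through a temporary silaketal tether, the closest known class being tethered type 2 reactions that give bridgehead-olefin bicyclo[5.3.1] systems. The cyclohexene closes by suprafacial bonding at both diene termini (C2 to C1 and C5 to C6), and the eight-membered 1,3-dioxa-2-silacyclooctane closes through the same C5–C6 bond with the tether necessarily endo. The five-atom tether cannot span the 1,4-positions, so it enforces the 1,3-relation of the C4 oxygen and the C6 acyl group against the para preference of an untethered 2-siloxydiene, while the C3 methyl group and the electron-poor enone keep the reaction in the normal-demand regime. C6 is the only new stereocentre and is set by C8: in the s-cis enone the carbonyl oxygen lies under the diene, the C8–O bond must point to the diene face, and the prenylmethyl group should take the site eclipsing C=O rather than the one pressed against C6–H, which from the 8R carbinol exposes the face that gives the C6 configuration of the target. The step therefore needs regioselectivity (tether length), facial selectivity (C8) and protection from enone polymerisation (high dilution and a radical inhibitor).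

Step 6
Reactants: 13 (5R,7R)-10-methyl-5-(3-methylbut-2-en-1-yl)-3,3-di(propan-2-yl)-2,4-dioxa-3-silabicyclo[5.3.1]undec-1(10)-en-6-one; 14 dimethyltitanocene
Product: 15 (5R,7R)-10-methyl-6-methylidene-5-(3-methylbut-2-en-1-yl)-3,3-di(propan-2-yl)-2,4-dioxa-3-silabicyclo[5.3.1]undec-1(10)-ene
Conditions: Cp2TiMe2 (3 equiv), toluene, 70 °C, dark
Reagents that add atoms: dimethyltitanocene, C[Ti](C)(C1C=CC=C1)C1C=CC=C1
Why: Petasis methylenation (non-basic titanocene methylidene) should convert the hindered α-siloxy ketone into the 1,1-disubstituted alkene while the ring carbonyl is still masked as the silyl enol ether and C6 is a bridgehead that cannot epimerise.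

Step 7
Reactants: 15 (5R,7R)-10-methyl-6-methylidene-5-(3-methylbut-2-en-1-yl)-3,3-di(propan-2-yl)-2,4-dioxa-3-silabicyclo[5.3.1]undec-1(10)-ene
Product: 17 (5R)-5-[(3R)-3-hydroxy-6-methylhepta-1,5-dien-2-yl]-2-methylcyclohex-2-en-1-one, via acetoxysilyl ether of the enone 16 (not isolated)
Conditions: Pd(OAc)2 (1.2 equiv), MeCN, 40 °C; then HF·pyridine, THF, 0 °C
Reagents that add atoms: none
Why: Saegusa–Ito oxidation uses the tether-derived, regiodefined C3=C4 silyl enol ether to form the palladium enolate and, after endocyclic β-hydride elimination, the C2=C3 enone, and fluoride then strips the silicon from O8 so that the tether leaves the molecule.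

Step 8
Reactants: 17 (5R)-5-[(3R)-3-hydroxy-6-methylhepta-1,5-dien-2-yl]-2-methylcyclohex-2-en-1-one; 18 acetic acid
Product: 19 (3S)-6-methyl-2-[(1R)-4-methyl-5-oxocyclohex-3-en-1-yl]hepta-1,5-dien-3-yl acetate
Conditions: PPh3, DIAD, toluene, 0 °C to rt
Reagents that add atoms: acetic acid, CC(=O)O
Why: Mitsunobu esterification should displace the allylic C8 oxyphosphonium by acetate with SN2 inversion, turning the 8R carbinol needed for the cycloaddition into the 8S acetate of the target.

Step 9
Reactants: 19 (3S)-6-methyl-2-[(1R)-4-methyl-5-oxocyclohex-3-en-1-yl]hepta-1,5-dien-3-yl acetate; 20 3-phenyl-2-(phenylsulfonyl)oxaziridine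
Product: 22 (3S)-2-[(1S,6S)-6-hydroxy-4-methyl-5-oxocyclohex-3-en-1-yl]-6-methylhepta-1,5-dien-3-yl acetate, via lithium cross-conjugated dienolate 21 (not isolated)
Conditions: LiN(SiMe3)2 (1.05 equiv), THF, −78 °C; then 20, −78 °C; aq. NH4Cl
Reagents that add atoms: 3-phenyl-2-(phenylsulfonyl)oxaziridine, O=S(=O)(c1ccccc1)N1OC1c1ccccc1
Why: Kinetic α′-deprotonation (the ketone is far more acidic than the acetate) gives the cross-conjugated dienolate, which the N-sulfonyloxaziridine should hydroxylate at C5 from the face opposite the adjacent C6 side chain, setting the 5,6-trans relation.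

Step 10
Reactants: 22 (3S)-2-[(1S,6S)-6-hydroxy-4-methyl-5-oxocyclohex-3-en-1-yl]-6-methylhepta-1,5-dien-3-yl acetate; 23 (2Z)-2-methylbut-2-enoic acid
Product: 25 (1S,6S)-6-[(3S)-3-(acetyloxy)-6-methylhepta-1,5-dien-2-yl]-3-methyl-2-oxocyclohex-3-en-1-yl (2Z)-2-methylbut-2-enoate, via angelic 2,4,6-trichlorobenzoic anhydride 24 (not isolated)
Conditions: 23, 2,4,6-trichlorobenzoyl chloride, Et3N, toluene, rt; then 22, 80 °C
Reagents that add atoms: (2Z)-2-methylbut-2-enoic acid, C/C=C(/C)C(O)=O
Why: Yamaguchi-type acylation through the trichlorobenzoyl mixed anhydride without a nucleophilic catalyst should esterify the hindered α-ketol with retention at C5 and without Z-to-E isomerisation of the angeloyl group.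

Step 11
Reactants: 25 (1S,6S)-6-[(3S)-3-(acetyloxy)-6-methylhepta-1,5-dien-2-yl]-3-methyl-2-oxocyclohex-3-en-1-yl (2Z)-2-methylbut-2-enoate
Product: 26 (1S,2S,6S)-6-[(3S)-3-(acetyloxy)-6-methylhepta-1,5-dien-2-yl]-2-hydroxy-3-methylcyclohex-3-en-1-yl (2Z)-2-methylbut-2-enoate
Conditions: NaBH4, CeCl3·7H2O, MeOH, −78 °C
Reagents that add atoms: none
Why: Luche reduction delivers hydride 1,2 and axially to the half-chair enone that carries the C5 and C6 substituents equatorial, which should give the equatorial C4 alcohol cis to the side chain and trans to the ester while the esters and the other alkenes stay intact.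

Step 12
Reactants: 26 (1S,2S,6S)-6-[(3S)-3-(acetyloxy)-6-methylhepta-1,5-dien-2-yl]-2-hydroxy-3-methylcyclohex-3-en-1-yl (2Z)-2-methylbut-2-enoate; 27 tert-butyl hydroperoxide
Product: 28 (1R,2R,3S,4S,6S)-4-[(3S)-3-(acetyloxy)-6-methylhepta-1,5-dien-2-yl]-2-hydroxy-1-methyl-7-oxabicyclo[4.1.0]heptan-3-yl (2Z)-2-methylbut-2-enoate
Conditions: VO(acac)2 (5 mol %), tBuOOH (decane), CH2Cl2, 0 °C to rt
Reagents that add atoms: tert-butyl hydroperoxide, CC(C)(C)OO
Why: Vanadium-catalysed hydroxyl-directed epoxidation delivers oxygen to C2=C3 from the face of the allylic C4 hydroxyl, i.e. syn to the side chain, a face that nucleophilic epoxidation of the enone would not reach, and it ignores the remote non-allylic alkenes.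

Step 13
Reactants: 28 (1R,2R,3S,4S,6S)-4-[(3S)-3-(acetyloxy)-6-methylhepta-1,5-dien-2-yl]-2-hydroxy-1-methyl-7-oxabicyclo[4.1.0]heptan-3-yl (2Z)-2-methylbut-2-enoate
Product: 29 (1S,3S,4S,6S)-4-[(3S)-3-(acetyloxy)-6-methylhepta-1,5-dien-2-yl]-1-methyl-2-oxo-7-oxabicyclo[4.1.0]heptan-3-yl (2Z)-2-methylbut-2-enoate
Conditions: Dess–Martin periodinane, pyridine, CH2Cl2, 0 °C to rt
Reagents that add atoms: none
Why: Dess–Martin oxidation of the secondary epoxy alcohol to the ketone is mild enough to spare the epoxide, the esters and the alkenes and touches none of the remaining stereocentres.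

## Compound list

1 | methyl (2R)-oxirane-2-carboxylate | COC(=O)[C@H]1CO1 | starting material
2 | (2-methylprop-1-en-1-yl)magnesium bromide | CC(C)=C[Mg]Br | starting material
3 | methyl (2R)-2-hydroxy-5-methylhex-4-enoate | COC(=O)[C@H](O)CC=C(C)C | intermediate
4 | N,O-dimethylhydroxylamine hydrochloride | CNOC.Cl | starting material
5 | (2R)-2-hydroxy-N-methoxy-N,5-dimethylhex-4-enamide | CON(C)C(=O)[C@H](O)CC=C(C)C | intermediate
6 | vinylmagnesium bromide | C=C[Mg]Br | starting material
7 | (4R)-4-hydroxy-7-methylocta-1,6-dien-3-one | C=CC(=O)[C@H](O)CC=C(C)C | intermediate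
8 | 3-methylbut-3-en-2-one | CC(=O)C(C)=C | starting material
9 | dichlorodi(propan-2-yl)silane | CC(C)[Si](Cl)(Cl)C(C)C | starting material
10 | lithium 3-methylbuta-1,3-dien-2-olate | [Li]OC(=C)C(C)=C | intermediate
11 | chloro[(3-methylbuta-1,3-dien-2-yl)oxy]di(propan-2-yl)silane | C=C(C)C(=C)O[Si](Cl)(C(C)C)C(C)C | intermediate
12 | (4R)-7-methyl-4-({[(3-methylbuta-1,3-dien-2-yl)oxy]di(propan-2-yl)silyl}oxy)octa-1,6-dien-3-one | C=CC(=O)[C@@H](CC=C(C)C)O[Si](C(C)C)(C(C)C)OC(=C)C(C)=C | intermediate
13 | (5R,7R)-10-methyl-5-(3-methylbut-2-en-1-yl)-3,3-di(propan-2-yl)-2,4-dioxa-3-silabicyclo[5.3.1]undec-1(10)-en-6-one | O=C([C@@H](CC=C(C)C)O[Si](C(C)C)(C(C)C)O1)[C@@H]2CCC(C)=C1C2 | intermediate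
14 | dimethyltitanocene | C[Ti](C)(C1C=CC=C1)C1C=CC=C1 | starting material
15 | (5R,7R)-10-methyl-6-methylidene-5-(3-methylbut-2-en-1-yl)-3,3-di(propan-2-yl)-2,4-dioxa-3-silabicyclo[5.3.1]undec-1(10)-ene | C=C([C@@H](CC=C(C)C)O[Si](C(C)C)(C(C)C)O1)[C@@H]2CCC(C)=C1C2 | intermediate
16 | {[(3R)-6-methyl-2-[(1R)-4-methyl-5-oxocyclohex-3-en-1-yl]hepta-1,5-dien-3-yl]oxy}di(propan-2-yl)silyl acetate | C=C([C@@H](CC=C(C)C)O[Si](C(C)C)(C(C)C)OC(C)=O)[C@@H]1CC=C(C)C(=O)C1 | intermediate
17 | (5R)-5-[(3R)-3-hydroxy-6-methylhepta-1,5-dien-2-yl]-2-methylcyclohex-2-en-1-one | C=C([C@@H](CC=C(C)C)O)[C@@H]1CC=C(C)C(=O)C1 | intermediate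
18 | acetic acid | CC(=O)O | starting material
19 | (3S)-6-methyl-2-[(1R)-4-methyl-5-oxocyclohex-3-en-1-yl]hepta-1,5-dien-3-yl acetate | C=C([C@H](CC=C(C)C)OC(C)=O)[C@@H]1CC=C(C)C(=O)C1 | intermediate
20 | 3-phenyl-2-(phenylsulfonyl)oxaziridine | O=S(=O)(c1ccccc1)N1OC1c1ccccc1 | starting material
21 | lithium (6R)-6-[(3S)-3-(acetyloxy)-6-methylhepta-1,5-dien-2-yl]-3-methylcyclohexa-1,3-dien-2-olate | C=C([C@H](CC=C(C)C)OC(C)=O)[C@@H]1CC=C(C)C(O[Li])=C1 | intermediate
22 | (3S)-2-[(1S,6S)-6-hydroxy-4-methyl-5-oxocyclohex-3-en-1-yl]-6-methylhepta-1,5-dien-3-yl acetate | C=C([C@H](CC=C(C)C)OC(C)=O)[C@@H]1CC=C(C)C(=O)[C@H]1O | intermediate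
23 | (2Z)-2-methylbut-2-enoic acid (angelic acid) | C/C=C(/C)C(O)=O | starting material
24 | (2Z)-2-methylbut-2-enoic 2,4,6-trichlorobenzoic anhydride | C/C=C(/C)C(=O)OC(=O)c1c(Cl)cc(Cl)cc1Cl | intermediate
25 | (1S,6S)-6-[(3S)-3-(acetyloxy)-6-methylhepta-1,5-dien-2-yl]-3-methyl-2-oxocyclohex-3-en-1-yl (2Z)-2-methylbut-2-enoate | C=C([C@H](CC=C(C)C)OC(C)=O)[C@@H]1CC=C(C)C(=O)[C@H]1OC(=O)/C(C)=C\C | intermediate
26 | (1S,2S,6S)-6-[(3S)-3-(acetyloxy)-6-methylhepta-1,5-dien-2-yl]-2-hydroxy-3-methylcyclohex-3-en-1-yl (2Z)-2-methylbut-2-enoate | C=C([C@H](CC=C(C)C)OC(C)=O)[C@@H]1CC=C(C)[C@H](O)[C@H]1OC(=O)/C(C)=C\C | intermediate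
27 | tert-butyl hydroperoxide | CC(C)(C)OO | starting material
28 | (1R,2R,3S,4S,6S)-4-[(3S)-3-(acetyloxy)-6-methylhepta-1,5-dien-2-yl]-2-hydroxy-1-methyl-7-oxabicyclo[4.1.0]heptan-3-yl (2Z)-2-methylbut-2-enoate | C=C([C@H](CC=C(C)C)OC(C)=O)[C@@H]1C[C@@H]2O[C@]2(C)[C@H](O)[C@H]1OC(=O)/C(C)=C\C | intermediate
29 | (1S,3S,4S,6S)-4-[(3S)-3-(acetyloxy)-6-methylhepta-1,5-dien-2-yl]-1-methyl-2-oxo-7-oxabicyclo[4.1.0]heptan-3-yl (2Z)-2-methylbut-2-enoate | C=C([C@H](CC=C(C)C)OC(C)=O)[C@@H]1C[C@@H]2O[C@]2(C)C(=O)[C@H]1OC(=O)/C(C)=C\C | target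

## Step count and risks

Total step count: 13. Longest linear sequence: 13 steps (1 to 29); 8 and 9 enter in step 4.

**Step 5 (cycloaddition).** What may go wrong: loss of facial discrimination, because the two tether-endo transition states that differ only in which C8 substituent eclipses the carbonyl may lie close together, or the s-trans enone rotamer may intervene and relay C8 in the opposite sense. Radical polymerisation of the vinyl ketone at the reaction temperature is a second drain.

Fallback (from 8 and 7, back to the route at 17): the tether is given up and the regiochemistry is instead dictated by a sulfur substituent in an intermolecular, hydrogen-bond-organised Diels–Alder reaction.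
- The lithium dienolate 10 made from 8 is sulfenylated (PhSSPh, THF, −78 °C) to 3-methyl-1-(phenylsulfanyl)but-3-en-2-one F1.
- Soft enolisation (tBuMe2SiOTf, Et3N, CH2Cl2, 0 °C) gives tert-butyl(dimethyl){[(1Z)-3-methyl-1-(phenylsulfanyl)buta-1,3-dien-2-yl]oxy}silane F2.
- F2 and the free ketol 7 are combined in toluene at 25–50 °C. The internally hydrogen-bonded s-cis ketol exposes one face, and the 1-phenylsulfanyl group outweighs the 2-siloxy group so that C5 bonds to C6. The endo adduct expected is (2R)-1-[(1S,2R)-3-{[tert-butyl(dimethyl)silyl]oxy}-4-methyl-2-(phenylsulfanyl)cyclohex-3-en-1-yl]-2-hydroxy-5-methylhex-4-en-1-one F3.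
- Non-basic methylenation (Cp2TiMe2 in excess, toluene, 70 °C) gives (3R)-2-[(1S,2R)-3-{[tert-butyl(dimethyl)silyl]oxy}-4-methyl-2-(phenylsulfanyl)cyclohex-3-en-1-yl]-6-methylhepta-1,5-dien-3-ol F4.
- Saegusa–Ito oxidation (Pd(OAc)2, MeCN) gives (5S,6R)-5-[(3R)-3-hydroxy-6-methylhepta-1,5-dien-2-yl]-2-methyl-6-(phenylsulfanyl)cyclohex-2-en-1-one F5.
- Reductive cleavage of the C5–S bond (SmI2, THF/MeOH, −78 °C) returns to 17.

**Step 8 (Mitsunobu acetate installation).** What may go wrong: E2 loss from the oxyphosphonium toward the conjugated triene (the C9 hydrogens are allylic), or SN2′ capture of acetate at the C14 methylene terminus.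

Fallback (from 17, back to the route at 19): inversion is uncoupled from acetylation. Mitsunobu esterification with the much more acidic 4-nitrobenzoic acid (PPh3, DIAD, toluene, −20 °C), whose ion pair collapses faster than elimination, should give (3S)-6-methyl-2-[(1R)-4-methyl-5-oxocyclohex-3-en-1-yl]hepta-1,5-dien-3-yl 4-nitrobenzoate F6. Methanolysis (K2CO3, MeOH, 0 °C) gives (5R)-5-[(3S)-3-hydroxy-6-methylhepta-1,5-dien-2-yl]-2-methylcyclohex-2-en-1-one F7, and ordinary acetylation (Ac2O, pyridine, DMAP) returns to 19.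

**Step 7 (Saegusa–Ito oxidation).** What may go wrong: slow silicon-to-palladium transfer at the hindered bridgehead dialkoxysilyl enol ether, or β-hydride loss toward the methyl group giving the exocyclic methylene ketone.

Fallback (from 15, back to the route at 17): the enol ether is used for halogenation–elimination instead. Bromination (N-bromosuccinimide, THF, −78 °C; bromine enters anti to the tether) should give 1-[({(3R)-2-[(1R,4R)-4-bromo-4-methyl-3-oxocyclohexyl]-6-methylhepta-1,5-dien-3-yl}oxy)di(propan-2-yl)silyl]pyrrolidine-2,5-dione F8. HF·pyridine frees (2R,5R)-2-bromo-5-[(3R)-3-hydroxy-6-methylhepta-1,5-dien-2-yl]-2-methylcyclohexan-1-one F9, and dehydrobromination (Li2CO3, LiBr, DMF, 100 °C) gives 17.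

## Further compounds

F1 | step 5 | 3-methyl-1-(phenylsulfanyl)but-3-en-2-one | C=C(C)C(=O)CSc1ccccc1
F2 | step 5 | tert-butyl(dimethyl){[(1Z)-3-methyl-1-(phenylsulfanyl)buta-1,3-dien-2-yl]oxy}silane | C=C(C)/C(O[Si](C)(C)C(C)(C)C)=C/Sc1ccccc1
F3 | step 5 | (2R)-1-[(1S,2R)-3-{[tert-butyl(dimethyl)silyl]oxy}-4-methyl-2-(phenylsulfanyl)cyclohex-3-en-1-yl]-2-hydroxy-5-methylhex-4-en-1-one | O=C([C@@H](CC=C(C)C)O)[C@@H]1CCC(C)=C(O[Si](C)(C)C(C)(C)C)[C@@H]1Sc1ccccc1
F4 | step 5 | (3R)-2-[(1S,2R)-3-{[tert-butyl(dimethyl)silyl]oxy}-4-methyl-2-(phenylsulfanyl)cyclohex-3-en-1-yl]-6-methylhepta-1,5-dien-3-ol | C=C([C@@H](CC=C(C)C)O)[C@@H]1CCC(C)=C(O[Si](C)(C)C(C)(C)C)[C@@H]1Sc1ccccc1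
F5 | step 5 | (5S,6R)-5-[(3R)-3-hydroxy-6-methylhepta-1,5-dien-2-yl]-2-methyl-6-(phenylsulfanyl)cyclohex-2-en-1-one | C=C([C@@H](CC=C(C)C)O)[C@@H]1CC=C(C)C(=O)[C@@H]1Sc1ccccc1
F6 | step 8 | (3S)-6-methyl-2-[(1R)-4-methyl-5-oxocyclohex-3-en-1-yl]hepta-1,5-dien-3-yl 4-nitrobenzoate | C=C([C@H](CC=C(C)C)OC(=O)c2ccc(cc2)[N+](=O)[O-])[C@@H]1CC=C(C)C(=O)C1
F7 | step 8 | (5R)-5-[(3S)-3-hydroxy-6-methylhepta-1,5-dien-2-yl]-2-methylcyclohex-2-en-1-one | C=C([C@H](CC=C(C)C)O)[C@@H]1CC=C(C)C(=O)C1
F8 | step 7 | 1-[({(3R)-2-[(1R,4R)-4-bromo-4-methyl-3-oxocyclohexyl]-6-methylhepta-1,5-dien-3-yl}oxy)di(propan-2-yl)silyl]pyrrolidine-2,5-dione | C=C([C@@H](CC=C(C)C)O[Si](C(C)C)(C(C)C)N2C(=O)CCC2=O)[C@@H]1CC[C@@](C)(Br)C(=O)C1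
F9 | step 7 | (2R,5R)-2-bromo-5-[(3R)-3-hydroxy-6-methylhepta-1,5-dien-2-yl]-2-methylcyclohexan-1-one | C=C([C@@H](CC=C(C)C)O)[C@@H]1CC[C@@](C)(Br)C(=O)C1
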